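**Strategy.** The carbocyclic ring of the tetrahydroquinoline is closed last, by joining C8 to C8a (quinoline numbering). In the open-chain precursor every pyridine carbon except C8a is substituted, and C8a lies next to N1. Once the nitrogen is protonated, C8a is the only position open to a nucleophilic primary radical at C8. One radical substitution therefore forms the C8–C8a bond and the six-membered ring (C4a, C5–C8, C8a) without touching the C5 stereocentre, which is set earlier by rhodium-catalysed asymmetric arylation of an (E)-enoate. The precursor is the (R)-configured 3-pyridylnonane with a terminal iodide three carbons from C5. N-oxidation then gives the target.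

Key step: step 12

Assumption: the C5 stereocentre of the target is R, and (S)-BINAP is taken to give the (3R) ester in step 7 by analogy with (E)-β-alkyl enoates such as crotonates; the configuration of 10 would be confirmed before going on.

Remark: the C4a boronate is built from a 4-pyridone so that the position of boron is fixed by the bromination in step 1, not by a C–H functionalisation of uncertain regiochemistry. Iodide 15 is not stored as the free base, because it could alkylate its own nitrogen intermolecularly; it is protonated before heating.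

**Route**

Step 1
Reactants: 1 3-methoxy-2-methylpyridin-4(1H)-one
Product: 2 5-bromo-3-methoxy-2-methylpyridin-4(1H)-one
Conditions: NBS (1.05 equiv), DMF, 0 °C to rt, dark
Reagents that add atoms: N-bromosuccinimide, O=C1CCC(=O)N1Br
Why: Electrophilic bromination of a 4-pyridone, a vinylogous amide that is nucleophilic at C3 and C5; C3 carries the methoxy group, so only C5 should be brominated.

Step 2
Reactants: 2 5-bromo-3-methoxy-2-methylpyridin-4(1H)-one
Product: 3 5-bromo-4-chloro-3-methoxy-2-methylpyridine
Conditions: POCl3 (neat), 95 °C; poured onto ice, neutralised with aq. NaHCO3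
Reagents that add atoms: phosphoryl chloride, O=P(Cl)(Cl)Cl
Why: Deoxychlorination of a 4-pyridone through its O-phosphorylated pyridinium, which chloride attacks at C4 by addition–elimination.

Step 3
Reactants: 3 5-bromo-4-chloro-3-methoxy-2-methylpyridine
Product: 4 5-bromo-3,4-dimethoxy-2-methylpyridine
Conditions: NaOMe (3 equiv), MeOH/DMSO 1:1, 80 °C
Reagents that add atoms: sodium methoxide, C[O-].[Na+]
Why: Nucleophilic aromatic substitution; C4 is γ to the ring nitrogen and can stabilise the Meisenheimer intermediate, whereas the C5 bromide (β to nitrogen) cannot, so only chloride should be displaced.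

Step 4
Reactants: 4 5-bromo-3,4-dimethoxy-2-methylpyridine
Product: 5 3,4-dimethoxy-2-methyl-5-(4,4,5,5-tetramethyl-1,3,2-dioxaborolan-2-yl)pyridine
Conditions: B2pin2 (1.2 equiv), PdCl2(dppf) (3 mol %), KOAc (3 equiv), 1,4-dioxane, 90 °C
Reagents that add atoms: bis(pinacolato)diboron, CC1(C)OB(OC1(C)C)B1OC(C)(C)C(C)(C)O1
Why: Miyaura borylation of a heteroaryl bromide (oxidative addition, acetate-assisted transmetalation from the diboron, reductive elimination), which places boron exactly where bromine was.

Step 5
Reactants: 6 6-phenylhexan-1-ol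
Product: 7 6-phenylhexanal
Conditions: TEMPO (10 mol %), PhI(OAc)2 (1.1 equiv), CH2Cl2, rt
Reagents that add atoms: none
Why: Oxoammonium-mediated (TEMPO) oxidation of a primary alcohol, which stops at the aldehyde under anhydrous conditions.

Step 6
Reactants: 7 6-phenylhexanal; 8 triethyl phosphonoacetate
Product: 9 ethyl (2E)-8-phenyloct-2-enoate
Conditions: NaH (1.1 equiv), THF, 0 °C to rt
Reagents that add atoms: none
Why: Horner–Wadsworth–Emmons olefination of an unbranched aldehyde with a stabilised phosphonate anion, which should give the (E)-enoate; any (Z)-isomer is removed by chromatography so that it cannot erode the selectivity of step 7.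

Step 7
Reactants: 5 3,4-dimethoxy-2-methyl-5-(4,4,5,5-tetramethyl-1,3,2-dioxaborolan-2-yl)pyridine; 9 ethyl (2E)-8-phenyloct-2-enoate
Product: 10 ethyl (3R)-3-(4,5-dimethoxy-6-methylpyridin-3-yl)-8-phenyloctanoate
Conditions: 5 (1.5 equiv), Rh(acac)(C2H4)2 (5 mol %), (S)-BINAP (6 mol %), K3PO4 (1 equiv), 1,4-dioxane/H2O 10:1, 90 °C
Reagents that add atoms: none
Why: Hayashi–Miyaura rhodium-catalysed asymmetric 1,4-addition (transmetalation to an aryl–rhodium BINAP complex, enantioface-selective insertion of the enoate, hydrolysis of the oxa-π-allyl rhodium); the new C3 stereocentre is controlled by the ligand, (S)-BINAP being expected to deliver the aryl group to the α-si face of the (E)-enoate and so to give the (3R) ester.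

Step 8
Reactants: 10 ethyl (3R)-3-(4,5-dimethoxy-6-methylpyridin-3-yl)-8-phenyloctanoate
Product: 11 (3R)-3-(4,5-dimethoxy-6-methylpyridin-3-yl)-8-phenyloctanal
Conditions: i-Bu2AlH (2.2 equiv), CH2Cl2, −78 °C; MeOH, then aq. potassium sodium tartrate
Reagents that add atoms: none
Why: Partial reduction of an ester by i-Bu2AlH, whose tetrahedral aluminium hemiacetal is stable at −78 °C and releases the aldehyde only on work-up; the second equivalent allows for coordination to the pyridine nitrogen, and the stereocentre is β to the carbonyl and cannot epimerise.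

Step 9
Reactants: 11 (3R)-3-(4,5-dimethoxy-6-methylpyridin-3-yl)-8-phenyloctanal
Product: 12 3,4-dimethoxy-2-methyl-5-[(4R)-9-phenylnon-1-en-4-yl]pyridine
Conditions: Ph3PCH3Br (1.5 equiv), KOtBu (1.4 equiv), THF, 0 °C to rt
Reagents that add atoms: methyltriphenylphosphonium bromide, C[P+](c1ccccc1)(c1ccccc1)c1ccccc1.[Br-]
Why: Wittig methylenation of an aldehyde with the non-stabilised ylide, which is not basic enough to deprotonate the C2 methyl group or the stereocentre.

Step 10
Reactants: 12 3,4-dimethoxy-2-methyl-5-[(4R)-9-phenylnon-1-en-4-yl]pyridine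
Product: 14 (4R)-4-(4,5-dimethoxy-6-methylpyridin-3-yl)-9-phenylnonan-1-ol, via B-alkyl-9-borabicyclononane 13 (not isolated)
Conditions: 9-BBN (2.5 equiv), THF, 0 to 50 °C; then 3 M NaOH, 30% H2O2, 0 °C to rt
Reagents that add atoms: 9-borabicyclo[3.3.1]nonane, [H]B1C2CCCC1CCC2 (boron and its ring in 13 only); hydrogen peroxide, OO (oxygen of 14)
Why: Anti-Markovnikov hydroboration of a terminal alkene with 9-BBN followed by oxidative C–B cleavage with retention; the excess borane allows for reversible complexation at the pyridine nitrogen.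

Step 11
Reactants: 14 (4R)-4-(4,5-dimethoxy-6-methylpyridin-3-yl)-9-phenylnonan-1-ol
Product: 15 5-[(4R)-1-iodo-9-phenylnonan-4-yl]-3,4-dimethoxy-2-methylpyridine
Conditions: PPh3 (1.3 equiv), imidazole (1.5 equiv), I2 (1.3 equiv), CH2Cl2, 0 °C to rt; product kept cold in solution and used at once
Reagents that add atoms: iodine, II
Why: Appel-type iodination, in which the alkoxyphosphonium ion of the primary alcohol is displaced by iodide in an SN2 reaction far from the stereocentre.

Step 12
Reactants: 15 5-[(4R)-1-iodo-9-phenylnonan-4-yl]-3,4-dimethoxy-2-methylpyridine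
Product: 16 (5R)-3,4-dimethoxy-2-methyl-5-(5-phenylpentyl)-5,6,7,8-tetrahydroquinoline
Conditions: CF3CO2H (2 equiv), dilauroyl peroxide (1.6 equiv, in portions), degassed ClCH2CH2Cl (0.02 M), reflux; aq. NaHCO3 work-up
Reagents that add atoms: none
Why: Thermolysis of dilauroyl peroxide gives undecyl radicals that abstract iodine from 15; the nucleophilic primary C8 radical adds to C8a of the protonated pyridine, and the adduct loses the C8a proton and is oxidised by further peroxide, which restores the aromatic ring and carries the chain. The closest known reaction type is the intramolecular Minisci homolytic alkylation of protonated pyridines by alkyl iodides with diacyl peroxides. The six-membered carbocycle (C4a, C5, C6, C7, C8, C8a) closes 6-exo-trig on the C8a=N1 iminium bond, that is, by ortho attack of a 4-arylbutyl-type radical. No stereocentre is formed; C5 never becomes a radical or cationic centre and should keep its R configuration. Only site selectivity is needed: C2, C3, C4 and C4a are all substituted, so C8a is the one position from which the adduct can rearomatise by proton loss, protonation makes this α-carbon the most electrophilic site, and ipso attack at C4a would be reversible. High dilution and portionwise peroxide should keep cyclisation ahead of reduction or dimerisation of the radical.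

Step 13
Reactants: 16 (5R)-3,4-dimethoxy-2-methyl-5-(5-phenylpentyl)-5,6,7,8-tetrahydroquinoline
Product: 17 (5R)-3,4-dimethoxy-2-methyl-5-(5-phenylpentyl)-5,6,7,8-tetrahydroquinoline 1-oxide
Conditions: mCPBA (1.1 equiv), CH2Cl2, 0 °C to rt; aq. K2CO3 wash
Reagents that add atoms: 3-chloroperbenzoic acid, OOC(=O)c1cccc(Cl)c1
Why: Peracid N-oxidation of an electron-rich 2,6-dialkylpyridine; the nitrogen lone pair is the only site in 16 that reacts with a peracid under these conditions.

**Compound list**

1 | 3-methoxy-2-methylpyridin-4(1H)-one | Cc1[nH]ccc(=O)c1OC | starting material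
2 | 5-bromo-3-methoxy-2-methylpyridin-4(1H)-one | Cc1[nH]cc(Br)c(=O)c1OC | intermediate
3 | 5-bromo-4-chloro-3-methoxy-2-methylpyridine | COc1c(Cl)c(Br)cnc1C | intermediate
4 | 5-bromo-3,4-dimethoxy-2-methylpyridine | COc1c(OC)c(C)ncc1Br | intermediate
5 | 3,4-dimethoxy-2-methyl-5-(4,4,5,5-tetramethyl-1,3,2-dioxaborolan-2-yl)pyridine | COc1c(OC)c(C)ncc1B1OC(C)(C)C(C)(C)O1 | intermediate
6 | 6-phenylhexan-1-ol | OCCCCCCc1ccccc1 | starting material
7 | 6-phenylhexanal | O=CCCCCCc1ccccc1 | intermediate
8 | triethyl phosphonoacetate | CCOC(=O)CP(=O)(OCC)OCC | starting material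
9 | ethyl (2E)-8-phenyloct-2-enoate | CCOC(=O)/C=C/CCCCCc1ccccc1 | intermediate
10 | ethyl (3R)-3-(4,5-dimethoxy-6-methylpyridin-3-yl)-8-phenyloctanoate | COc1c(OC)c(C)ncc1[C@H](CCCCCc1ccccc1)CC(=O)OCC | intermediate
11 | (3R)-3-(4,5-dimethoxy-6-methylpyridin-3-yl)-8-phenyloctanal | COc1c(OC)c(C)ncc1[C@H](CCCCCc1ccccc1)CC=O | intermediate
12 | 3,4-dimethoxy-2-methyl-5-[(4R)-9-phenylnon-1-en-4-yl]pyridine | COc1c(OC)c(C)ncc1[C@H](CCCCCc1ccccc1)CC=C | intermediate
13 | 9-[(4S)-4-(4,5-dimethoxy-6-methylpyridin-3-yl)-9-phenylnonyl]-9-borabicyclo[3.3.1]nonane (same geometry as 12; the descriptor changes only because boron ranks below carbon) | COc1c(OC)c(C)ncc1[C@H](CCCCCc1ccccc1)CCCB1C2CCCC1CCC2 | intermediate (not isolated)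
14 | (4R)-4-(4,5-dimethoxy-6-methylpyridin-3-yl)-9-phenylnonan-1-ol | COc1c(OC)c(C)ncc1[C@H](CCCCCc1ccccc1)CCCO | intermediate
15 | 5-[(4R)-1-iodo-9-phenylnonan-4-yl]-3,4-dimethoxy-2-methylpyridine | COc1c(OC)c(C)ncc1[C@H](CCCCCc1ccccc1)CCCI | intermediate (key-step precursor)
16 | (5R)-3,4-dimethoxy-2-methyl-5-(5-phenylpentyl)-5,6,7,8-tetrahydroquinoline | COc1c(OC)c(C)nc2c1[C@H](CCCCCc1ccccc1)CCC2 | intermediate (key-step product)
17 | (5R)-3,4-dimethoxy-2-methyl-5-(5-phenylpentyl)-5,6,7,8-tetrahydroquinoline 1-oxide | COc1c(OC)c(C)[n+]([O-])c2c1[C@H](CCCCCc1ccccc1)CCC2 | target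

**Step count**

Total: 13 steps. Longest linear sequence: 11 steps (steps 1–4, then 7–13); the enoate branch (steps 5–6) joins at step 7.

**Steps most likely to fail**

Step 12. The iodine-transfer chain may be too slow, so that the C8 radical is reduced before it cyclises, or iodide and acid at reflux may cleave the C4 methyl ether. The fallback makes the same C8 radical by oxidative decarboxylation and so avoids both iodide and the atom-transfer chain. It sets out from aldehyde 11. Wittig olefination with ethyl (triphenylphosphoranylidene)acetate (CH2Cl2, rt) should give ethyl (2E,5R)-5-(4,5-dimethoxy-6-methylpyridin-3-yl)-10-phenyldec-2-enoate F1. Hydrogenation (H2, 1 atm, Pd/C, EtOAc) should give ethyl (5R)-5-(4,5-dimethoxy-6-methylpyridin-3-yl)-10-phenyldecanoate F2. Saponification (LiOH, THF/H2O) should give (5R)-5-(4,5-dimethoxy-6-methylpyridin-3-yl)-10-phenyldecanoic acid F3. A classical decarboxylative Minisci closure (AgNO3 20 mol %, (NH4)2S2O8 2 equiv, CF3CO2H 1.5 equiv, MeCN/H2O, 70 °C) should then form C8–C8a and return to the route at 16, before step 13.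

Step 7. Protodeboronation of the electron-rich, ortho-methoxy pyridylboronate and binding of the pyridine nitrogen to rhodium may outrun transmetalation and insertion, or the facial selectivity may be too low. The fallback is an auxiliary-controlled cuprate addition and sets out from enoate 9 and bromide 4. Saponification of 9 (LiOH, THF/H2O) should give (2E)-8-phenyloct-2-enoic acid F4. Its mixed pivalic anhydride (PivCl, Et3N, THF, −20 °C) acylates (4S)-4-phenyl-1,3-oxazolidin-2-one (LiCl, Et3N) to (4S)-4-phenyl-3-[(2E)-8-phenyloct-2-enoyl]-1,3-oxazolidin-2-one F5. Bromine–magnesium exchange on 4 (i-PrMgCl·LiCl, THF, rt) gives (4,5-dimethoxy-6-methylpyridin-3-yl)magnesium chloride F6. With CuBr·SMe2 (THF, −40 to −10 °C) F6 should add to the chelated s-cis imide anti to the phenyl group, giving (4S)-3-[(3R)-3-(4,5-dimethoxy-6-methylpyridin-3-yl)-8-phenyloctanoyl]-4-phenyl-1,3-oxazolidin-2-one F7. Any minor diastereomer is removed by chromatography. Transesterification with EtOMgBr (from EtMgBr and EtOH, THF, 0 °C) returns to the route at ester 10.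

Step 8. The reduction may run past the aldehyde to the alcohol, or stall because aluminium is held by the pyridine nitrogen. The fallback reduces fully and re-oxidises. It sets out from ester 10: LiAlH4 (THF, 0 °C) should give (3R)-3-(4,5-dimethoxy-6-methylpyridin-3-yl)-8-phenyloctan-1-ol F8, and Dess–Martin periodinane (CH2Cl2, NaHCO3, rt) should oxidise it to aldehyde 11, where the route resumes.

**Further compounds**

F1 | step 12 | ethyl (2E,5R)-5-(4,5-dimethoxy-6-methylpyridin-3-yl)-10-phenyldec-2-enoate | COc1c(OC)c(C)ncc1[C@H](CCCCCc1ccccc1)C/C=C/C(=O)OCC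
F2 | step 12 | ethyl (5R)-5-(4,5-dimethoxy-6-methylpyridin-3-yl)-10-phenyldecanoate | COc1c(OC)c(C)ncc1[C@H](CCCCCc1ccccc1)CCCC(=O)OCC
F3 | step 12 | (5R)-5-(4,5-dimethoxy-6-methylpyridin-3-yl)-10-phenyldecanoic acid | COc1c(OC)c(C)ncc1[C@H](CCCCCc1ccccc1)CCCC(=O)O
F4 | step 7 | (2E)-8-phenyloct-2-enoic acid | OC(=O)/C=C/CCCCCc1ccccc1
F5 | step 7 | (4S)-4-phenyl-3-[(2E)-8-phenyloct-2-enoyl]-1,3-oxazolidin-2-one | O=C(/C=C/CCCCCc1ccccc1)N1[C@@H](c2ccccc2)COC1=O
F6 | step 7 | (4,5-dimethoxy-6-methylpyridin-3-yl)magnesium chloride | COc1c(OC)c(C)ncc1[Mg]Cl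
F7 | step 7 | (4S)-3-[(3R)-3-(4,5-dimethoxy-6-methylpyridin-3-yl)-8-phenyloctanoyl]-4-phenyl-1,3-oxazolidin-2-one | COc1c(OC)c(C)ncc1[C@H](CCCCCc1ccccc1)CC(=O)N1[C@@H](c2ccccc2)COC1=O
F8 | step 8 | (3R)-3-(4,5-dimethoxy-6-methylpyridin-3-yl)-8-phenyloctan-1-ol | COc1c(OC)c(C)ncc1[C@H](CCCCCc1ccccc1)CCO
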